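The readings were generated by integration from invented constants, noise included.

The starting material left at the last reading, 93.6 % in the grey run and 86.8 % in the violet run, was where I began: the two runs differ in their free catalyst, and the new flask lies between them.

| flask | starting material | partner | free catalyst | remark | time |
|---|---|---|---|---|---|
| grey | 0.010 M | 0.012 M | 1 mM | run made earlier |  |
| violet | 0.010 M | 0.012 M | 2.2 mM | run made earlier |  |
| flask | 0.010 M | 0.0120 M | 1.5 mM |  | 4.0 h |

| run | time / h | product / % | starting material / % |
|---|---|---|---|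
| grey | 0.167 | 0 | 99.7 |
| grey | 0.500 | 0 | 98.4 |
| grey | 0.833 | 0.5 | 96.8 |
| grey | 1.33 | 1.1 | 96.6 |
| grey | 2.00 | 3.5 | 94.8 |
| grey | 2.50 | 3.8 | 93.6 |
| violet | 0.200 | 0.2 | 97.0 |
| violet | 0.333 | 0.3 | 97.6 |
| violet | 0.500 | 0.7 | 95.4 |
| violet | 0.833 | 0.6 | 93.9 |
| violet | 1.33 | 1.9 | 92.0 |
| violet | 2.50 | 5.9 | 86.8 |

(standard deviation of a reading: 0.5 percentage points)

1. concentration of product at 4.0 h, in M
2. concentration of starting material at 4.0 h, in M



I froze the catalyst at its charge, which makes the loss pseudo-first-order, and divided the logarithm of charge over leftover by free catalyst times time. The grey run gave 0.00735 M⁻¹ s⁻¹ and the violet run 0.00715 M⁻¹ s⁻¹. Taken separately to the flask, they gave [starting material] of 0.00853 M and 0.00857 M, apart by 0.37 percentage points of the charge, with a reading's scatter at 0.5 points. So I pooled them, summed logarithms over summed catalyst-times, into the loss constant 0.00721 M⁻¹ s⁻¹, which gave 0.00856 M.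

For the product I used the gap, the starting material that is neither left nor product. In the violet run it read 6.10 % at 1.33 h and 7.30 % at 2.50 h, so I froze it in time and scaled it with catalyst. Here the two ways parted: the grey run's 2.60 % scaled to 3.90 % for the flask, the violet run's to 4.98 %. The grey run was the weaker, since scaling multiplies its scatter by 1.50 and the violet run's by 0.682. Keeping the violet figure, I expected [product] of 9.45 × 10⁻⁴ M.

The forecast gave 9.200 × 10⁻⁴ M and 0.00857 M, slightly different figures, on the ground that “Starting-material loss is first order in catalyst”. The flask gave 8.89 × 10⁻⁴ M and 0.00868 M.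

    partner + free catalyst ⇌ catalyst intermediate A (K = 28.0 M⁻¹, k = 1.70 M⁻¹ s⁻¹)
    starting material + catalyst intermediate A ⇌ catalyst intermediate B (K = 110 M⁻¹, k = 0.0680 M⁻¹ s⁻¹)
    catalyst intermediate B → by-product + catalyst intermediate C (k = 6.20 × 10⁻⁴ s⁻¹)
    catalyst intermediate C ⇌ catalyst intermediate D (K = 6.30, k = 5.70 × 10⁻⁴ s⁻¹)
    catalyst intermediate D → free catalyst + product (k = 0.0130 s⁻¹)
    2 catalyst intermediate B ⇌ resting dimer, settled at all times (K = 6200 M⁻¹)

Read back from this result, the loss constant is 0.00654 M⁻¹ s⁻¹, a little below mine. The product in this flask stayed low in part because of the way back from catalyst intermediate A to partner and free catalyst, acting together with the time allowed: without that way back the flask gives 0.00161 M instead of 8.89 × 10⁻⁴ M, and left for 40.0 h it gives 0.00647 M. For the same flask read at 2.5 h, the loss constant gives [starting material] of 0.00907 M and, with the frozen gap, [product] of 4.30 × 10⁻⁴ M. The computed values are 0.00907 M and 4.80 × 10⁻⁴ M.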